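## Retrosynthetic overview

1. The C2=C3 bond of the tetraenoyl chain is made last, by a boron-templated condensation of the acetyl CH3 of an unprotected 3-acetyl-1,4-dihydroxy-5-aryl-2-pyridone with the (8R)-trienal (new method).
2. The trienal comes from two 2-carbon Wittig/acetal homologations of (2E,4R)-2,4-dimethylhex-2-enal, which comes from SeO2 oxidation of the E-methyl of (4R)-2,4-dimethylhex-2-ene, the Wolff–Kishner product of (3R)-3,5-dimethylhex-4-enal.
3. The single stereocentre (C10) is set by iminium-catalysed conjugate addition of potassium isobutenyltrifluoroborate to crotonaldehyde.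
4. The pyridone comes from BBr3 demethylation, N-oxidation and C3 lithiation/acetylation of the Suzuki product of 5-bromo-2,4-dimethoxypyridine and 4-methoxyphenylboronic acid.
5. Rings: none is built. The benzene and pyridine rings are bought and joined first (Suzuki); the pyridine becomes the 1-hydroxy-2-pyridone at the end of that branch.

Assumption: starting materials 1, 2, 8, 13, 14 and 16 are bought; catalyst-bound species and species that exist only until aqueous work-up (iminium ions, betaines, tetrahedral adducts, borate esters) are not numbered.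

## Route

Step 1
Reactants: 1 (E)-but-2-enal; 2 potassium trifluoro(2-methylprop-1-en-1-yl)borate
Product: 3 (3R)-3,5-dimethylhex-4-enal
Conditions: (2S,5S)-5-benzyl-2-tert-butyl-3-methylimidazolidin-4-one·HCl (20 mol%), HF (48% aq., 1 equiv), DME, −20 °C; 1 in excess
Reagents that add atoms: none
Why: Iminium-ion organocatalysis (imidazolidinone-catalysed conjugate addition of an alkenyltrifluoroborate): the benzyl group shields one face of the (E)-iminium ion of 1, so the electron-rich isobutenyl group adds to the open Re face of C3 and sets the (R) methyl stereocentre, while HF traps the boron as KBF4.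

Step 2
Reactants: 3 (3R)-3,5-dimethylhex-4-enal
Product: 5 (4R)-2,4-dimethylhex-2-ene, via hydrazone 4 (not isolated)
Conditions: N2H4·H2O, KOH, diethylene glycol, 130 °C then 200 °C (product distils)
Reagents that add atoms: none
Why: Wolff–Kishner reduction (Huang-Minlon) turns CH2–CHO into the ethyl group; the stereocentre is β to the hydrazone carbon and is not epimerised, and the isolated trisubstituted alkene is inert to KOH.

Step 3
Reactants: 5 (4R)-2,4-dimethylhex-2-ene
Product: 7 (2E,4R)-2,4-dimethylhex-2-enal, via allylic alcohol 6 (not isolated)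
Conditions: SeO2 (1.5 equiv), 1,4-dioxane–H2O (50:1), 90 °C
Reagents that add atoms: selenium dioxide, O=[Se]=O
Why: Riley allylic oxidation (ene reaction then [2,3]-sigmatropic shift) attacks the more substituted alkene terminus and selectively the E-methyl group, giving the (E)-enal without touching the allylic stereocentre.

Step 4
Reactants: 7 (2E,4R)-2,4-dimethylhex-2-enal; 8 tributyl(1,3-dioxolan-2-ylmethyl)phosphonium bromide
Product: 10 (2E,4E,6R)-4,6-dimethylocta-2,4-dienal, via dienyl dioxolane 9 (not isolated)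
Conditions: 8 (1.3 equiv), NaH (1.2 equiv), 18-crown-6 (cat.), THF, 0 °C→rt (ylide pre-formed); then 1 M HCl, THF, rt
Reagents that add atoms: water, O
Why: Wittig two-carbon homologation with a tributylphosphonium acetal ylide gives the E-vinyl dioxolane, and mild acid hydrolysis unmasks the aldehyde and equilibrates any Z isomer to the E,E-dienal; no free base remains to deprotonate the γ-stereocentre.

Step 5
Reactants: 10 (2E,4E,6R)-4,6-dimethylocta-2,4-dienal; 8 tributyl(1,3-dioxolan-2-ylmethyl)phosphonium bromide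
Product: 12 (2E,4E,6E,8R)-6,8-dimethyldeca-2,4,6-trienal, via trienyl dioxolane 11 (not isolated)
Conditions: 8 (1.3 equiv), NaH (1.2 equiv), 18-crown-6 (cat.), THF, 0 °C→rt; then 1 M HCl, THF, rt
Reagents that add atoms: water, O
Why: A second Wittig acetal homologation followed by acid hydrolysis and E-equilibration extends the dienal to the all-E trienal.

Step 6
Reactants: 13 5-bromo-2,4-dimethoxypyridine; 14 (4-methoxyphenyl)boronic acid
Product: 15 2,4-dimethoxy-5-(4-methoxyphenyl)pyridine
Conditions: Pd(dppf)Cl2 (3 mol%), K2CO3, 1,4-dioxane–H2O (4:1), 90 °C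
Reagents that add atoms: none
Why: Suzuki–Miyaura cross-coupling of the 5-bromopyridine with the arylboronic acid; the methyl ethers are inert.

Step 7
Reactants: 15 2,4-dimethoxy-5-(4-methoxyphenyl)pyridine; 16 N-methoxy-N-methylacetamide
Product: 18 1-[2,4-dimethoxy-5-(4-methoxyphenyl)pyridin-3-yl]ethan-1-one, via 3-pyridyllithium 17 (not isolated)
Conditions: t-BuLi (1.05 equiv), THF, −78 °C; then 16 (1.5 equiv), −78→0 °C; 1 M HCl
Reagents that add atoms: none
Why: Directed ortho-metalation removes the C3–H flanked by two methoxy groups, and the hindered pyridyllithium is acylated once by the Weinreb amide through a chelated tetrahedral adduct that collapses only on acidic quench.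

Step 8
Reactants: 18 1-[2,4-dimethoxy-5-(4-methoxyphenyl)pyridin-3-yl]ethan-1-one
Product: 19 3-acetyl-2,4-dimethoxy-5-(4-methoxyphenyl)pyridine 1-oxide
Conditions: mCPBA (2 equiv), CH2Cl2, 0→40 °C
Reagents that add atoms: mCPBA (3-chloroperoxybenzoic acid), O=C(OO)c1cccc(Cl)c1
Why: Peracid N-oxidation of the pyridine: the 4-methoxy group keeps the ring nitrogen nucleophilic, while the twisted, doubly ortho-substituted acetyl group resists Baeyer–Villiger oxidation.

Step 9
Reactants: 19 3-acetyl-2,4-dimethoxy-5-(4-methoxyphenyl)pyridine 1-oxide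
Product: 20 3-acetyl-1,4-dihydroxy-5-(4-hydroxyphenyl)pyridin-2(1H)-one
Conditions: BBr3 (6 equiv), CH2Cl2, −78 °C→rt; then H2O
Reagents that add atoms: none
Why: BBr3 ether cleavage removes all three O-methyl groups by bromide attack on the boron-activated ethers, and the released 2-hydroxypyridine N-oxide tautomerises to the 1-hydroxy-2-pyridone.

Step 10
Reactants: 20 3-acetyl-1,4-dihydroxy-5-(4-hydroxyphenyl)pyridin-2(1H)-one; 12 (2E,4E,6E,8R)-6,8-dimethyldeca-2,4,6-trienal
Product: 23 3-[(2E,4E,6E,8E,10R)-8,10-dimethyldodeca-2,4,6,8-tetraenoyl]-1,4-dihydroxy-5-(4-hydroxyphenyl)pyridin-2(1H)-one, via bis(difluoroboron) chelate 21 (not isolated), via tetraenone bis(difluoroboron) chelate 22 (not isolated)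
Conditions: BF3·OEt2 (excess), EtOAc, 50 °C, evaporate; 12 (1.2 equiv), iPr2NEt (0.3 equiv), 4 Å MS, MeCN, 30 °C; then THF–H2O, 45 °C
Reagents that add atoms: none
Why: Proposed new method: a boron-templated Claisen–Schmidt (Knoevenagel-type) condensation of an unprotected 3-acetyl-1,4-dihydroxy-2-pyridone with a polyenal, in which BF3 ties up both acidic chelating sites as difluoroboron chelates (O4/acetyl-O dioxaborine and N–O/C2=O), so the N–OH and 4-OH are masked and the acetyl CH3 becomes acidic enough for a hindered tertiary amine to form the boron dienolate, which adds to the aldehyde of 12 and loses water (E1cB) to the all-E chelate that aqueous THF hydrolyses to 23; because no primary or secondary amine is present, 12 cannot form an iminium ion or polyenamine and the remote C10 stereocentre is carried through unchanged; the closest known reaction type is the Pabon-type boron-complex condensation of β-diketones with aldehydes (curcuminoid synthesis) and the Knoevenagel condensation of 4-methyl-2,2-difluoro-1,3,2-dioxaborines, neither shown for N-hydroxy-2-pyridones or for polyenals with an epimerisable vinylogous stereocentre.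

## Compound list

1 | (E)-but-2-enal | C/C=C/C=O | starting material
2 | potassium trifluoro(2-methylprop-1-en-1-yl)borate | CC(C)=C[B-](F)(F)F.[K+] | starting material
3 | (3R)-3,5-dimethylhex-4-enal | O=CC[C@@H](C)C=C(C)C | intermediate
4 | [(3R)-3,5-dimethylhex-4-en-1-ylidene]hydrazine (hydrazone of 3) | NN=CC[C@@H](C)C=C(C)C | intermediate (not isolated)
5 | (4R)-2,4-dimethylhex-2-ene | CC[C@@H](C)C=C(C)C | intermediate
6 | (2E,4R)-2,4-dimethylhex-2-en-1-ol | CC[C@@H](C)/C=C(C)/CO | intermediate (not isolated)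
7 | (2E,4R)-2,4-dimethylhex-2-enal | CC[C@@H](C)/C=C(C)/C=O | intermediate
8 | tributyl(1,3-dioxolan-2-ylmethyl)phosphonium bromide | CCCC[P+](CCCC)(CCCC)CC1OCCO1.[Br-] | starting material
9 | 2-[(1E,3E,5R)-3,5-dimethylhepta-1,3-dien-1-yl]-1,3-dioxolane | CC[C@@H](C)/C=C(C)/C=C/C1OCCO1 | intermediate (not isolated)
10 | (2E,4E,6R)-4,6-dimethylocta-2,4-dienal | CC[C@@H](C)/C=C(C)/C=C/C=O | intermediate
11 | 2-[(1E,3E,5E,7R)-5,7-dimethylnona-1,3,5-trien-1-yl]-1,3-dioxolane | CC[C@@H](C)/C=C(C)/C=C/C=C/C1OCCO1 | intermediate (not isolated)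
12 | (2E,4E,6E,8R)-6,8-dimethyldeca-2,4,6-trienal | CC[C@@H](C)/C=C(C)/C=C/C=C/C=O | intermediate
13 | 5-bromo-2,4-dimethoxypyridine | COc1cc(OC)c(Br)cn1 | starting material
14 | (4-methoxyphenyl)boronic acid | COc1ccc(B(O)O)cc1 | starting material
15 | 2,4-dimethoxy-5-(4-methoxyphenyl)pyridine | COc1ccc(-c2cnc(OC)cc2OC)cc1 | intermediate
16 | N-methoxy-N-methylacetamide | CC(=O)N(C)OC | starting material
17 | [2,4-dimethoxy-5-(4-methoxyphenyl)pyridin-3-yl]lithium | [Li]c1c(OC)ncc(-c2ccc(OC)cc2)c1OC | intermediate (not isolated)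
18 | 1-[2,4-dimethoxy-5-(4-methoxyphenyl)pyridin-3-yl]ethan-1-one | COc1ccc(-c2cnc(OC)c(C(C)=O)c2OC)cc1 | intermediate
19 | 3-acetyl-2,4-dimethoxy-5-(4-methoxyphenyl)pyridine 1-oxide | COc1ccc(-c2c[n+]([O-])c(OC)c(C(C)=O)c2OC)cc1 | intermediate
20 | 3-acetyl-1,4-dihydroxy-5-(4-hydroxyphenyl)pyridin-2(1H)-one | CC(=O)c1c(O)c(-c2ccc(O)cc2)cn(O)c1=O | intermediate
21 | bis(difluoroboron) chelate of 20 (one BF2 bridging O4 and the acetyl O, one BF2 bridging N–O and the C2 O) | CC1=[O+][B-](F)(F)OC2=C1C1=[O+][B-](F)(F)ON1C=C2c1ccc(O)cc1 | intermediate (not isolated)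
22 | bis(difluoroboron) chelate of 23 (same two chelate rings, all-E tetraenyl chain, 10R) | CC[C@@H](C)/C=C(C)/C=C/C=C/C=C/C1=[O+][B-](F)(F)OC2=C1C1=[O+][B-](F)(F)ON1C=C2c1ccc(O)cc1 | intermediate (not isolated)
23 | 3-[(2E,4E,6E,8E,10R)-8,10-dimethyldodeca-2,4,6,8-tetraenoyl]-1,4-dihydroxy-5-(4-hydroxyphenyl)pyridin-2(1H)-one | CC[C@@H](C)/C=C(C)/C=C/C=C/C=C/C(=O)c1c(O)c(-c2ccc(O)cc2)cn(O)c1=O | target

## Step count and risks

Total steps: 10. Longest linear sequence: 6 (steps 1–5, then step 10); the pyridone branch is steps 6–9.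

Three steps most likely to fail:

Step 10 (the proposed new condensation). The doubly chelated polyene may be attacked by the amine, the chelates may hydrolyse poorly, or C10 may epimerise in the electron-poor chelate. The fallback uses known chemistry and sets out from 20 and 12. O-Allylation of the N–OH and the phenol (allyl bromide, K2CO3, DMF) gives 3-acetyl-1-(allyloxy)-5-[4-(allyloxy)phenyl]-4-hydroxypyridin-2(1H)-one F4. Its dianion (LDA, THF, −78 °C) adds to 12 to give the β-hydroxy ketone 3-[(4E,6E,8E,10R)-3-hydroxy-8,10-dimethyldodeca-4,6,8-trienoyl]-1-(allyloxy)-5-[4-(allyloxy)phenyl]-4-hydroxypyridin-2(1H)-one F5. Dehydration (MsCl, Et3N, then DBU) gives 1-(allyloxy)-5-[4-(allyloxy)phenyl]-3-[(2E,4E,6E,8E,10R)-8,10-dimethyldodeca-2,4,6,8-tetraenoyl]-4-hydroxypyridin-2(1H)-one F6. Pd(PPh3)4 and morpholine in THF remove both allyl groups and the fallback comes back to the route at 23.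

Step 1 (reactivity and ee of a purely aliphatic alkenyltrifluoroborate). The fallback sets out from 2. Pd-catalysed Suzuki–Miyaura coupling of 2 with 3-chlorobut-2-enal gives the achiral dienal (2E)-3,5-dimethylhexa-2,4-dienal F1; an E/Z mixture is acceptable. Organocatalytic transfer hydrogenation then reduces it (Hantzsch ester, 2-tert-butyl-3-methylimidazolidin-4-one trichloroacetate, CHCl3, −30 °C). This is a stereoconvergent iminium hydride addition at C3; the (S)-catalyst is expected to give the (R) product, and the antipode is used if the rotation shows otherwise. The fallback comes back to the route at 3.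

Step 8 (N-oxidation of a weakly basic, hindered 2-methoxy-3-acylpyridine; possible Baeyer–Villiger side reaction). The fallback sets out from 18. BBr3 demethylation gives 3-acetyl-4-hydroxy-5-(4-hydroxyphenyl)pyridin-2(1H)-one F2. Persilylation (HMDS, TMSCl) gives 3-acetyl-2,4-bis(trimethylsilyloxy)-5-[4-(trimethylsilyloxy)phenyl]pyridine F3. This is N-hydroxylated with MoO5·pyridine·HMPA (oxidation of the silylated lactim nitrogen) and desilylated on aqueous EDTA work-up. The fallback comes back to the route at 20.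

Further compounds
F1 | step 1 | (2E)-3,5-dimethylhexa-2,4-dienal | CC(C)=C/C(C)=C/C=O
F2 | step 8 | 3-acetyl-4-hydroxy-5-(4-hydroxyphenyl)pyridin-2(1H)-one | CC(=O)c1c(O)c(-c2ccc(O)cc2)c[nH]c1=O
F3 | step 8 | 3-acetyl-2,4-bis(trimethylsilyloxy)-5-[4-(trimethylsilyloxy)phenyl]pyridine | CC(=O)c1c(O[Si](C)(C)C)ncc(-c2ccc(O[Si](C)(C)C)cc2)c1O[Si](C)(C)C
F4 | step 10 | 3-acetyl-1-(allyloxy)-5-[4-(allyloxy)phenyl]-4-hydroxypyridin-2(1H)-one | CC(=O)c1c(O)c(-c2ccc(OCC=C)cc2)cn(OCC=C)c1=O
F5 | step 10 | 3-[(4E,6E,8E,10R)-3-hydroxy-8,10-dimethyldodeca-4,6,8-trienoyl]-1-(allyloxy)-5-[4-(allyloxy)phenyl]-4-hydroxypyridin-2(1H)-one | CC[C@@H](C)/C=C(C)/C=C/C=C/C(O)CC(=O)c1c(O)c(-c2ccc(OCC=C)cc2)cn(OCC=C)c1=O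
F6 | step 10 | 1-(allyloxy)-5-[4-(allyloxy)phenyl]-3-[(2E,4E,6E,8E,10R)-8,10-dimethyldodeca-2,4,6,8-tetraenoyl]-4-hydroxypyridin-2(1H)-one | CC[C@@H](C)/C=C(C)/C=C/C=C/C=C/C(=O)c1c(O)c(-c2ccc(OCC=C)cc2)cn(OCC=C)c1=O
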